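## The problem

Target 29 is an open C8 chain, numbered here from the oxirane CH2 (C1) to the chloromethyl carbon (C8), with methyl branches on C3 and C7. It carries a terminal oxirane (C1–C2), five halogens and five stereocentres (C2, C3, C4, C6, C7), of which C3 (Cl) and C7 (Br) are fully substituted. The halogens sit in two vicinal pairs, C3–Cl/C4–Br and C6–Cl/C7–Br, separated by the single methylene C5, so the chain is best built by joining a C1–C4 half and a C5–C8 half, and neither pair can be relied on to control the other. In each pair a secondary and a tertiary carbon bear different halogens; at C6/C7 chlorine is on the secondary and bromine on the tertiary carbon, which no undirected alkene halogenation gives, and a leaving group on C4 or C6 cannot be displaced without the neighbouring tertiary halogen taking part. The plan turns that participation into the method: each pair is drawn from a haliranium ion made from a defined halohydrin, so the configurations of the C4 and C6 carbinols and of the tertiary C–X bonds at C3 and C7 become the four C–halogen centres with inversion at every carbon. C2 can come from the chiral pool and steer C3; C3 and a chiral reagent can fix C4; C7 needs its own asymmetric reaction; C6, next to a quaternary carbon whose methyl and chloromethyl arms differ little, has the weakest handle. The oxirane will not survive halide or acid and must be closed last, the tertiary halides and the secondary bromide exclude strong base, Lewis acids and reducing metals late on, a bromine next to C=N or C=O would be lost in any reductive step, and every free β-halo alkoxide closes to an epoxide. What allows a convergent union is the 1,3-relationship of C4 and C6 across C5: with C4 as C=N and C6 as C–O they are ring atoms of a 2-isoxazoline, so C4–C5 can be made by adding a C1–C4 nitrile oxide to the vinyl group of a C5–C8 dichloride.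

## Retrosynthesis

**Oxirane.** The O–C1 bond of 29 is cut first, giving monotosylate 28, diol 27 and acetonide 26. This is preferred to methylene transfer onto a C2 aldehyde because the C2–O bond is never broken and C2 comes unchanged from the chiral pool. 26 has no epoxide and tolerates the halide chemistry before it. The forward step must sulfonylate only the primary hydroxyl and close the ring with a base too weak to eliminate HBr or to close the C2 alkoxide onto C3.

**C6/C7 pair.** The C6–Cl and C7–Br bonds of 26 are cut together: triflate 25 of chlorohydrin 24 ionises with the C7 chlorine bridging to C6, and bromide opens the chloriranium ion at the tertiary carbon. Direct substitution at C6 is not an option (hindered, participating neighbour), and chlorobromination of a C6=C7 alkene would place the halogens the other way round. 24 has a carbinol at C6, which a cycloaddition can supply, and only chlorine at C7 and C8. The forward step needs participation by the C7 chlorine to outrun every other pathway and bromide to attack C7.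

**C3/C4 pair.** The C3–Cl and C4–Br bonds of 24 (as silyl ether 23) are traced likewise to triflate 22 of bromohydrin 21: bromine bridges from C3 to C4 and chloride opens at the tertiary C3. Bromine is a far better neighbouring group than chlorine, so this relay is placed first and the C6 oxygen stays silylated meanwhile.

**C3 bromine.** The C3–Br bond of 21 is cut to epoxide 20, which comes from hydroxy mesylate 19, mesylate 18 and alcohol 17. Carrying the bromine from the start would be shorter, but it fails twice: an α-bromo aldoxime loses HBr to a nitrosoalkene under the basic conditions that generate the dipole, and a bromine α to the isoxazoline C=N (later the ketone) would not survive reductive N–O cleavage. A tertiary silyloxy group is inert in both steps and later becomes the epoxide oxygen. The net result is stereospecific: chlorine ends where the C3 oxygen of 17 stood (two inversions) and bromine where the C4 hydroxyl of 17 stood (two inversions).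

**C4 carbinol and unmasking.** Alcohol 17 goes back to ketone 16 (reagent-controlled reduction), 16 to β-hydroxy ketone 15 by removing the C6 silyl group, and 15 to isoxazoline 14 by N–O cleavage. A ketone next to the quaternary C3 is a good substrate for an oxazaborolidine reduction, so C4 does not depend on substrate bias alone.

**Key cut.** 14 is cut at C4–C5 and C6–O into nitrile oxide 13 and alkene 11. This is the only disconnection that separates the two halide regions at the unfunctionalised C5 and returns both carbinols needed for the two relays from one ring. Both partners are small and are made independently. The forward reaction must be regioselective (oxygen to C6) and select one alkene face.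

**Nitrile oxide half.** 13 comes from hydroximoyl chloride 12 and oxime 7, made from aldehyde 6. Ozonolysis links 6 to vinyl carbinol 5/4, and the C3–C4 bond of 4 is cut to methyl ketone 3 and a vinyl Grignard reagent. Ketone 3 comes from Weinreb amide 2 and the commercial ester 1. C3 is set by 1,2-induction from C2 in a chelated ketone addition.

**Alkene half.** 11 comes from aldehyde 10 by methylenation, 10 from alcohol 9, and 9 from methallyl alcohol 8 by enantioselective dichlorination, which creates C7 and installs both chlorines in one step.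

## Roads not taken

Alternative 1: The cut is at the C6–Cl and C7–Br bonds of a small fragment. Allylation of aldehyde 10 would give homoallylic chlorohydrin A1; its triflate ionises with chlorine bridging and bromide opens at the tertiary carbon to give A2. The merit is that the least precedented event of the whole synthesis is tested on a five-step intermediate, and the C6 carbinol can be set by a reagent-controlled allylboration. That is better control of C6 than the cycloaddition offers, and it is a real advantage over the chosen plan, which runs the same chlorine shift at step 19 and sets C6 with weak bias at step 10. The weakness is what follows: C1–C4 must be grown linearly from the vinyl group of A2 with a tertiary bromide already on board. The vinyl carbon lacks C3, so a trisubstituted C3=C4 alkene has to be made (for example by cross-metathesis with the second-generation Grubbs catalyst, with poor geometry control) and then bromochlorinated with only remote stereocentres to direct the face. The chosen plan sets against this a convergent union and a stereospecific origin for C3 and C4 (chelate-controlled addition, oxazaborolidine reduction, epoxide, bromiranium ion).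

Alternative 2: The cut is at C1–C2 and O–C1. Dimethylsulfonium methylide adds to the C2 aldehyde A3 and the betaine closes to oxirane A4. The merits are real: no protecting group on C1/C2 and two steps fewer at the end than acetonide hydrolysis and sulfonylation. The weak points are three. C2 is created by 1,2-induction from a quaternary C3 whose methyl and chain substituents must be told apart. The ylide is a base and nucleophile towards an α-bromo aldehyde, whose adduct can displace bromide to a 2,3-epoxide. A4 must then carry a free oxirane through two triflation and halide steps that open epoxides. The chosen plan pays the two extra steps to take C2 from the chiral pool without ever breaking its C–O bond and to close the oxirane after the last halide has been introduced.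

Alternative 3: The cut is at C5–C6 and C4–Br. The α-chloro acyl radical from bromochloroacetyl imide A5 (auxiliary of the enantiomeric series that favours the drawn C6 configuration; RuCl2(PPh3)3 or CuCl with a bipyridine) adds to the vinyl group of tertiary chloride A6, and bromine transfer gives A7. It forms a skeletal bond and the C4–Br bond in one redox-neutral step with C3–Cl already in place, so it needs no bromine relay and reaches the C1–C6 core in fewer steps than steps 10–17 of the chosen route; in step economy to that point it is better. Its weak points are stereochemical. Bromine transfer to a radical beside the quaternary C3 and the α-chloro imide centre C6 (epimerisable) are both poorly controlled. C7 must then be built from the imide carbonyl as a tertiary bromide of defined configuration, for which there is no stereospecific route from a tertiary alcohol. The chosen plan is longer but has a stereospecific answer for both tertiary halides and reagent control at C4.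

Key step: step 10

Assumption: in step 7 the hand of the Schiff-base ligand that leads to (S)-9 is taken from the sense of induction known for other 2-substituted allyl alcohols and is to be confirmed by correlation of 9.

## Route

Step 1
Reactants: 1 methyl (4S)-2,2-dimethyl-1,3-dioxolane-4-carboxylate
Product: 2 (4S)-N-methoxy-N,2,2-trimethyl-1,3-dioxolane-4-carboxamide
Conditions: MeNH(OMe)·HCl, i-PrMgCl, THF, −20 °C
Reagents that add atoms: N,O-dimethylhydroxylamine hydrochloride, CNOC.Cl
Why: Weinreb amide formation by aminolysis of the ester with the magnesium amide; the low temperature should keep the α-alkoxy centre C2 intact.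

Step 2
Reactants: 2 (4S)-N-methoxy-N,2,2-trimethyl-1,3-dioxolane-4-carboxamide
Product: 3 1-[(4S)-2,2-dimethyl-1,3-dioxolan-4-yl]ethan-1-one
Conditions: MeMgBr, THF, 0 °C
Reagents that add atoms: methylmagnesium bromide, C[Mg]Br
Why: Grignard addition to a Weinreb amide stops at the ketone because the chelated tetrahedral intermediate survives until work-up.

Step 3
Reactants: 3 1-[(4S)-2,2-dimethyl-1,3-dioxolan-4-yl]ethan-1-one
Product: 4 (2S)-2-[(4S)-2,2-dimethyl-1,3-dioxolan-4-yl]but-3-en-2-ol
Conditions: CH2=CHMgBr, MgBr2·OEt2, CH2Cl2/THF, −78 °C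
Reagents that add atoms: vinylmagnesium bromide, C=C[Mg]Br
Why: Cram-chelate Grignard addition to an α-alkoxy ketone: magnesium bridges the carbonyl oxygen and the ring oxygen on C2 and vinyl enters anti to the ring CH2, which should set C3 with its oxygen where the chlorine of the target will stand.

Step 4
Reactants: 4 (2S)-2-[(4S)-2,2-dimethyl-1,3-dioxolan-4-yl]but-3-en-2-ol
Product: 5 triethyl{[(2S)-2-[(4S)-2,2-dimethyl-1,3-dioxolan-4-yl]but-3-en-2-yl]oxy}silane
Conditions: TESOTf, 2,6-lutidine, CH2Cl2, −78 → 0 °C
Reagents that add atoms: triethylsilyl trifluoromethanesulfonate, CC[Si](CC)(CC)OS(=O)(=O)C(F)(F)F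
Why: Silylation of a tertiary alcohol with a silyl triflate; the TES ether prevents chelation or hydride delivery from this oxygen in step 13 and can later be removed beside a TBS ether.

Step 5
Reactants: 5 triethyl{[(2S)-2-[(4S)-2,2-dimethyl-1,3-dioxolan-4-yl]but-3-en-2-yl]oxy}silane
Product: 6 (2R)-2-[(4S)-2,2-dimethyl-1,3-dioxolan-4-yl]-2-[(triethylsilyl)oxy]propanal
Conditions: O3, CH2Cl2/MeOH, −78 °C; then PPh3
Reagents that add atoms: ozone, [O-][O+]=O
Why: Ozonolysis with reductive work-up turns the vinyl group into the C4 aldehyde; the α-carbon is quaternary and cannot epimerise.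

Step 6
Reactants: 6 (2R)-2-[(4S)-2,2-dimethyl-1,3-dioxolan-4-yl]-2-[(triethylsilyl)oxy]propanal
Product: 7 (1E,2S)-2-[(4S)-2,2-dimethyl-1,3-dioxolan-4-yl]-2-[(triethylsilyl)oxy]propanal oxime
Conditions: NH2OH·HCl, pyridine, EtOH, rt
Reagents that add atoms: hydroxylamine hydrochloride, NO.Cl
Why: Oxime condensation of a hindered aldehyde; pyridine buffering keeps the silyl ether and acetonide intact.

Step 7
Reactants: 8 2-methylprop-2-en-1-ol
Product: 9 (2S)-2,3-dichloro-2-methylpropan-1-ol
Conditions: t-BuOCl, ClTi(OiPr)3, chiral tridentate Schiff-base ligand (20 mol%), hexanes, −20 °C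
Reagents that add atoms: tert-butyl hypochlorite, CC(C)(C)OCl; chlorotitanium triisopropoxide, CC(C)O[Ti](Cl)(OC(C)C)OC(C)C
Why: Titanium-catalysed enantioselective dichlorination of an allylic alcohol, a reaction type known for 2-substituted allyl alcohols; anti addition of electrophilic chlorine and titanium-bound chloride on the ligand-selected face sets C7 and places both chlorines.

Step 8
Reactants: 9 (2S)-2,3-dichloro-2-methylpropan-1-ol
Product: 10 (2S)-2,3-dichloro-2-methylpropanal
Conditions: Dess–Martin periodinane, CH2Cl2, 0 °C → rt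
Reagents that add atoms: none
Why: Dess–Martin oxidation of a primary alcohol under neutral conditions; with no α-hydrogen the aldehyde can neither epimerise nor eliminate HCl.

Step 9
Reactants: 10 (2S)-2,3-dichloro-2-methylpropanal
Product: 11 (3S)-3,4-dichloro-3-methylbut-1-ene
Conditions: Ph3PCH3Br, KN(SiMe3)2, THF, −78 → 0 °C
Reagents that add atoms: methyltriphenylphosphonium bromide, C[P+](c1ccccc1)(c1ccccc1)c1ccccc1.[Br-]
Why: Wittig methylenation of an α-quaternary aldehyde; the volatile tertiary allylic chloride is kept cold, free of Lewis acid and used as a solution so that it does not ionise or transpose.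

Step 10
Reactants: 7 (1E,2S)-2-[(4S)-2,2-dimethyl-1,3-dioxolan-4-yl]-2-[(triethylsilyl)oxy]propanal oxime; 11 (3S)-3,4-dichloro-3-methylbut-1-ene
Product: 14 (5R)-5-[(2S)-1,2-dichloropropan-2-yl]-3-{(1S)-1-[(4S)-2,2-dimethyl-1,3-dioxolan-4-yl]-1-[(triethylsilyl)oxy]ethyl}-4,5-dihydro-1,2-oxazole, via hydroximoyl chloride 12 (not isolated), via nitrile oxide 13 (not isolated)
Conditions: NCS, DMF, rt; then 11 (excess), Et3N (slow addition), CH2Cl2, 0 °C → rt
Reagents that add atoms: none
Why: Chlorination of oxime 7 gives 12, loss of HCl gives nitrile oxide 13, and 13 adds to the vinyl group of 11 in a concerted, asynchronous [3+2] cycloaddition; the closest known reaction type is the nitrile oxide–alkene cycloaddition to 2-isoxazolines used as masked β-hydroxy ketones. The isoxazoline ring closes by cycloaddition, the C4–C5 and C6–O bonds forming in the same step. Regioselectivity (oxygen on the substituted carbon C6) is secured by the monosubstituted alkene. Base-induced side reactions are excluded because the carbon next to the dipole is quaternary and bears a silyloxy group that cannot leave in a 1,4-elimination, and 11 has no acidic hydrogen. The hindered dipole should dimerise slowly, and slow addition of base with excess alkene suppresses the furoxan. The new centre C6 is controlled only by the allylic quaternary centre C7: the required (5R) isomer arises from the staggered transition states with the C7–Cl bond inside and the methyl anti, or the C7–Cl bond anti and the methyl outside. Because methyl and chloromethyl differ little, only a modest preference is expected and the C6 epimers are to be separated by chromatography at this stage.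

Step 11
Reactants: 14 (5R)-5-[(2S)-1,2-dichloropropan-2-yl]-3-{(1S)-1-[(4S)-2,2-dimethyl-1,3-dioxolan-4-yl]-1-[(triethylsilyl)oxy]ethyl}-4,5-dihydro-1,2-oxazole
Product: 15 (2R,5R,6S)-6,7-dichloro-2-[(4S)-2,2-dimethyl-1,3-dioxolan-4-yl]-5-hydroxy-6-methyl-2-[(triethylsilyl)oxy]heptan-3-one
Conditions: Mo(CO)6, MeCN/H2O, 80 °C
Reagents that add atoms: water, O
Why: Reductive N–O cleavage of a 2-isoxazoline by zerovalent molybdenum and hydrolysis of the β-hydroxy imine; no halogen is α to the C=N, so the unactivated alkyl chlorides, silyl ether and acetonide should be spared.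

Step 12
Reactants: 15 (2R,5R,6S)-6,7-dichloro-2-[(4S)-2,2-dimethyl-1,3-dioxolan-4-yl]-5-hydroxy-6-methyl-2-[(triethylsilyl)oxy]heptan-3-one
Product: 16 (2R,5R,6S)-5-[(tert-butyldimethylsilyl)oxy]-6,7-dichloro-2-[(4S)-2,2-dimethyl-1,3-dioxolan-4-yl]-6-methyl-2-[(triethylsilyl)oxy]heptan-3-one
Conditions: TBSOTf, 2,6-lutidine, CH2Cl2, −78 °C
Reagents that add atoms: tert-butyldimethylsilyl trifluoromethanesulfonate, CC(C)(C)[Si](C)(C)OS(=O)(=O)C(F)(F)F
Why: Low-temperature silylation of the hindered secondary alcohol is faster than enol silylation; the TBS ether is a non-participating neighbour for the bromine relay in step 17.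

Step 13
Reactants: 16 (2R,5R,6S)-5-[(tert-butyldimethylsilyl)oxy]-6,7-dichloro-2-[(4S)-2,2-dimethyl-1,3-dioxolan-4-yl]-6-methyl-2-[(triethylsilyl)oxy]heptan-3-one
Product: 17 (2S,3R,5R,6S)-5-[(tert-butyldimethylsilyl)oxy]-6,7-dichloro-2-[(4S)-2,2-dimethyl-1,3-dioxolan-4-yl]-6-methyl-2-[(triethylsilyl)oxy]heptan-3-ol
Conditions: (S)-Me-CBS oxazaborolidine (20 mol%), BH3·SMe2, THF, −30 °C
Reagents that add atoms: none
Why: Corey–Bakshi–Shibata reduction with the quaternary C3 side as the large group sets C4; the Felkin–Anh preference (hydride anti to the C3–O bond, methyl beside the incoming hydride) points the same way, so reagent and substrate are matched.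

Step 14
Reactants: 17 (2S,3R,5R,6S)-5-[(tert-butyldimethylsilyl)oxy]-6,7-dichloro-2-[(4S)-2,2-dimethyl-1,3-dioxolan-4-yl]-6-methyl-2-[(triethylsilyl)oxy]heptan-3-ol
Product: 18 (2R,3R,5R,6S)-5-[(tert-butyldimethylsilyl)oxy]-6,7-dichloro-2-[(4S)-2,2-dimethyl-1,3-dioxolan-4-yl]-6-methyl-2-[(triethylsilyl)oxy]heptan-3-yl methanesulfonate
Conditions: MsCl, Et3N, CH2Cl2, −20 → 0 °C
Reagents that add atoms: methanesulfonyl chloride, CS(=O)(=O)Cl
Why: Mesylation through the sulfene works on hindered secondary alcohols, and the C4 hydroxyl is the only free one.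

Step 15
Reactants: 18 (2R,3R,5R,6S)-5-[(tert-butyldimethylsilyl)oxy]-6,7-dichloro-2-[(4S)-2,2-dimethyl-1,3-dioxolan-4-yl]-6-methyl-2-[(triethylsilyl)oxy]heptan-3-yl methanesulfonate
Product: 20 (4S)-4-[(2S,3S)-3-{(2R,3S)-2-[(tert-butyldimethylsilyl)oxy]-3,4-dichloro-3-methylbutyl}-2-methyloxiran-2-yl]-2,2-dimethyl-1,3-dioxolane, via hydroxy mesylate 19 (not isolated)
Conditions: HF·pyridine, pyridine, THF, 0 °C; then K2CO3, MeOH, 0 °C → rt
Reagents that add atoms: none
Why: Buffered fluoride removes the TES ether faster than the hindered secondary TBS ether, and the tertiary alkoxide then closes the oxirane by intramolecular Williamson substitution (3-exo-tet) with inversion at C4.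

Step 16
Reactants: 20 (4S)-4-[(2S,3S)-3-{(2R,3S)-2-[(tert-butyldimethylsilyl)oxy]-3,4-dichloro-3-methylbutyl}-2-methyloxiran-2-yl]-2,2-dimethyl-1,3-dioxolane
Product: 21 (2R,3S,5R,6S)-2-bromo-5-[(tert-butyldimethylsilyl)oxy]-6,7-dichloro-2-[(4S)-2,2-dimethyl-1,3-dioxolan-4-yl]-6-methylheptan-3-ol
Conditions: LiBr, AcOH, THF, 0 °C → rt
Reagents that add atoms: lithium bromide, [Li+].[Br-]
Why: Acid-assisted anti opening of a trisubstituted epoxide by bromide at the tertiary carbon, with inversion at C3; the regioisomeric bromohydrin would ionise to the same bromiranium ion, so the regiochemistry of this opening is not critical.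

Step 17
Reactants: 21 (2R,3S,5R,6S)-2-bromo-5-[(tert-butyldimethylsilyl)oxy]-6,7-dichloro-2-[(4S)-2,2-dimethyl-1,3-dioxolan-4-yl]-6-methylheptan-3-ol
Product: 23 (4S)-4-[(2R,3R,5R,6S)-3-bromo-5-[(tert-butyldimethylsilyl)oxy]-2,6,7-trichloro-6-methylheptan-2-yl]-2,2-dimethyl-1,3-dioxolane, via triflate 22 (not isolated)
Conditions: Tf2O, 2,6-di-tert-butyl-4-methylpyridine, CH2Cl2, −78 °C; then Bu4NCl, −78 → 0 °C
Reagents that add atoms: tetrabutylammonium chloride, CCCC[N+](CCCC)(CCCC)CCCC.[Cl-]
Why: Anchimerically assisted displacement of a β-bromo sulfonate: the C3 bromine expels triflate to give a bromiranium ion (inversion at C4), and chloride opens it at the tertiary carbon as in a Markovnikov bromochlorination (inversion at C3). A non-nucleophilic base keeps the ion from being trapped by pyridine.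

Step 18
Reactants: 23 (4S)-4-[(2R,3R,5R,6S)-3-bromo-5-[(tert-butyldimethylsilyl)oxy]-2,6,7-trichloro-6-methylheptan-2-yl]-2,2-dimethyl-1,3-dioxolane
Product: 24 (2S,3R,5R,6R)-5-bromo-1,2,6-trichloro-6-[(4S)-2,2-dimethyl-1,3-dioxolan-4-yl]-2-methylheptan-3-ol
Conditions: HF·pyridine, THF, 0 °C → rt
Reagents that add atoms: none
Why: Acidic fluoride desilylation; no alkoxide is formed, so the chlorohydrin cannot close to an epoxide and HBr is not eliminated.

Step 19
Reactants: 24 (2S,3R,5R,6R)-5-bromo-1,2,6-trichloro-6-[(4S)-2,2-dimethyl-1,3-dioxolan-4-yl]-2-methylheptan-3-ol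
Product: 26 (4S)-4-[(2R,3R,5S,6S)-3,6-dibromo-2,5,7-trichloro-6-methylheptan-2-yl]-2,2-dimethyl-1,3-dioxolane, via triflate 25 (not isolated)
Conditions: Tf2O, 2,6-di-tert-butyl-4-methylpyridine, CH2Cl2, −78 °C; then Bu4NBr, −78 → 0 °C
Reagents that add atoms: tetrabutylammonium bromide, CCCC[N+](CCCC)(CCCC)CCCC.[Br-]
Why: Ionisation of a β-chloro triflate to a chloriranium ion (inversion at C6) and capture by bromide at the tertiary carbon (inversion at C7); chloriranium ions from β-chloro sulfonates are configurationally stable and open with external nucleophiles at the more substituted carbon.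

Step 20
Reactants: 26 (4S)-4-[(2R,3R,5S,6S)-3,6-dibromo-2,5,7-trichloro-6-methylheptan-2-yl]-2,2-dimethyl-1,3-dioxolane
Product: 27 (2S,3R,4R,6S,7S)-4,7-dibromo-3,6,8-trichloro-3,7-dimethyloctane-1,2-diol
Conditions: CF3CO2H/H2O (9:1), CH2Cl2, 0 °C
Reagents that add atoms: none
Why: Acid hydrolysis of the acetonide; both tertiary halides are flanked by electron-withdrawing carbons and should not ionise at 0 °C.

Step 21
Reactants: 27 (2S,3R,4R,6S,7S)-4,7-dibromo-3,6,8-trichloro-3,7-dimethyloctane-1,2-diol
Product: 29 (2S)-2-[(2R,3R,5S,6S)-3,6-dibromo-2,5,7-trichloro-6-methylheptan-2-yl]oxirane, via primary tosylate 28 (not isolated)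
Conditions: TsCl, Et3N, Bu2SnO (5 mol%), CH2Cl2, 0 °C; then K2CO3, MeOH, 0 °C
Reagents that add atoms: none
Why: Tin-catalysed selective tosylation of the primary hydroxyl followed by intramolecular Williamson closure; the C2–O bond is retained, so C2 keeps its chiral-pool configuration, and closure onto the primary sulfonate is far faster than attack on the tertiary C3 chloride or elimination.

## Compound list

1 | methyl (4S)-2,2-dimethyl-1,3-dioxolane-4-carboxylate | COC(=O)[C@@H]1COC(C)(C)O1 | starting material
2 | (4S)-N-methoxy-N,2,2-trimethyl-1,3-dioxolane-4-carboxamide | CON(C)C(=O)[C@@H]1COC(C)(C)O1 | intermediate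
3 | 1-[(4S)-2,2-dimethyl-1,3-dioxolan-4-yl]ethan-1-one | CC(=O)[C@@H]1COC(C)(C)O1 | intermediate
4 | (2S)-2-[(4S)-2,2-dimethyl-1,3-dioxolan-4-yl]but-3-en-2-ol | C=C[C@](C)(O)[C@@H]1COC(C)(C)O1 | intermediate
5 | triethyl{[(2S)-2-[(4S)-2,2-dimethyl-1,3-dioxolan-4-yl]but-3-en-2-yl]oxy}silane | C=C[C@](C)(O[Si](CC)(CC)CC)[C@@H]1COC(C)(C)O1 | intermediate
6 | (2R)-2-[(4S)-2,2-dimethyl-1,3-dioxolan-4-yl]-2-[(triethylsilyl)oxy]propanal | O=C[C@](C)(O[Si](CC)(CC)CC)[C@@H]1COC(C)(C)O1 | intermediate
7 | (1E,2S)-2-[(4S)-2,2-dimethyl-1,3-dioxolan-4-yl]-2-[(triethylsilyl)oxy]propanal oxime | O/N=C/[C@](C)(O[Si](CC)(CC)CC)[C@@H]1COC(C)(C)O1 | intermediate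
8 | 2-methylprop-2-en-1-ol | C=C(C)CO | starting material
9 | (2S)-2,3-dichloro-2-methylpropan-1-ol | OC[C@](C)(Cl)CCl | intermediate
10 | (2S)-2,3-dichloro-2-methylpropanal | O=C[C@](C)(Cl)CCl | intermediate
11 | (3S)-3,4-dichloro-3-methylbut-1-ene | C=C[C@](C)(Cl)CCl | intermediate
12 | (2R)-2-[(4S)-2,2-dimethyl-1,3-dioxolan-4-yl]-N-hydroxy-2-[(triethylsilyl)oxy]propanimidoyl chloride | ON=C(Cl)[C@](C)(O[Si](CC)(CC)CC)[C@@H]1COC(C)(C)O1 | intermediate (not isolated)
13 | (2S)-2-[(4S)-2,2-dimethyl-1,3-dioxolan-4-yl]-2-[(triethylsilyl)oxy]propanenitrile oxide | [O-][N+]#C[C@](C)(O[Si](CC)(CC)CC)[C@@H]1COC(C)(C)O1 | intermediate (not isolated)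
14 | (5R)-5-[(2S)-1,2-dichloropropan-2-yl]-3-{(1S)-1-[(4S)-2,2-dimethyl-1,3-dioxolan-4-yl]-1-[(triethylsilyl)oxy]ethyl}-4,5-dihydro-1,2-oxazole | C[C@](O[Si](CC)(CC)CC)(C1=NO[C@H](C1)[C@](C)(Cl)CCl)[C@@H]1COC(C)(C)O1 | intermediate
15 | (2R,5R,6S)-6,7-dichloro-2-[(4S)-2,2-dimethyl-1,3-dioxolan-4-yl]-5-hydroxy-6-methyl-2-[(triethylsilyl)oxy]heptan-3-one | C[C@](O[Si](CC)(CC)CC)(C(=O)C[C@@H](O)[C@](C)(Cl)CCl)[C@@H]1COC(C)(C)O1 | intermediate
16 | (2R,5R,6S)-5-[(tert-butyldimethylsilyl)oxy]-6,7-dichloro-2-[(4S)-2,2-dimethyl-1,3-dioxolan-4-yl]-6-methyl-2-[(triethylsilyl)oxy]heptan-3-one | C[C@](O[Si](CC)(CC)CC)(C(=O)C[C@@H](O[Si](C)(C)C(C)(C)C)[C@](C)(Cl)CCl)[C@@H]1COC(C)(C)O1 | intermediate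
17 | (2S,3R,5R,6S)-5-[(tert-butyldimethylsilyl)oxy]-6,7-dichloro-2-[(4S)-2,2-dimethyl-1,3-dioxolan-4-yl]-6-methyl-2-[(triethylsilyl)oxy]heptan-3-ol | C[C@](O[Si](CC)(CC)CC)([C@H](O)C[C@@H](O[Si](C)(C)C(C)(C)C)[C@](C)(Cl)CCl)[C@@H]1COC(C)(C)O1 | intermediate
18 | (2R,3R,5R,6S)-5-[(tert-butyldimethylsilyl)oxy]-6,7-dichloro-2-[(4S)-2,2-dimethyl-1,3-dioxolan-4-yl]-6-methyl-2-[(triethylsilyl)oxy]heptan-3-yl methanesulfonate | C[C@](O[Si](CC)(CC)CC)([C@H](OS(C)(=O)=O)C[C@@H](O[Si](C)(C)C(C)(C)C)[C@](C)(Cl)CCl)[C@@H]1COC(C)(C)O1 | intermediate
19 | (2R,3R,5R,6S)-5-[(tert-butyldimethylsilyl)oxy]-6,7-dichloro-2-[(4S)-2,2-dimethyl-1,3-dioxolan-4-yl]-2-hydroxy-6-methylheptan-3-yl methanesulfonate | C[C@](O)([C@H](OS(C)(=O)=O)C[C@@H](O[Si](C)(C)C(C)(C)C)[C@](C)(Cl)CCl)[C@@H]1COC(C)(C)O1 | intermediate (not isolated)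
20 | (4S)-4-[(2S,3S)-3-{(2R,3S)-2-[(tert-butyldimethylsilyl)oxy]-3,4-dichloro-3-methylbutyl}-2-methyloxiran-2-yl]-2,2-dimethyl-1,3-dioxolane | C[C@@]1(O[C@H]1C[C@@H](O[Si](C)(C)C(C)(C)C)[C@](C)(Cl)CCl)[C@@H]2COC(C)(C)O2 | intermediate
21 | (2R,3S,5R,6S)-2-bromo-5-[(tert-butyldimethylsilyl)oxy]-6,7-dichloro-2-[(4S)-2,2-dimethyl-1,3-dioxolan-4-yl]-6-methylheptan-3-ol | C[C@@](Br)([C@@H](O)C[C@@H](O[Si](C)(C)C(C)(C)C)[C@](C)(Cl)CCl)[C@@H]1COC(C)(C)O1 | intermediate
22 | (2S,3S,5R,6S)-2-bromo-5-[(tert-butyldimethylsilyl)oxy]-6,7-dichloro-2-[(4S)-2,2-dimethyl-1,3-dioxolan-4-yl]-6-methylheptan-3-yl trifluoromethanesulfonate | C[C@@](Br)([C@@H](OS(=O)(=O)C(F)(F)F)C[C@@H](O[Si](C)(C)C(C)(C)C)[C@](C)(Cl)CCl)[C@@H]1COC(C)(C)O1 | intermediate (not isolated)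
23 | (4S)-4-[(2R,3R,5R,6S)-3-bromo-5-[(tert-butyldimethylsilyl)oxy]-2,6,7-trichloro-6-methylheptan-2-yl]-2,2-dimethyl-1,3-dioxolane | C[C@](Cl)([C@H](Br)C[C@@H](O[Si](C)(C)C(C)(C)C)[C@](C)(Cl)CCl)[C@@H]1COC(C)(C)O1 | intermediate
24 | (2S,3R,5R,6R)-5-bromo-1,2,6-trichloro-6-[(4S)-2,2-dimethyl-1,3-dioxolan-4-yl]-2-methylheptan-3-ol | C[C@](Cl)([C@H](Br)C[C@@H](O)[C@](C)(Cl)CCl)[C@@H]1COC(C)(C)O1 | intermediate
25 | (2S,3R,5R,6R)-5-bromo-1,2,6-trichloro-6-[(4S)-2,2-dimethyl-1,3-dioxolan-4-yl]-2-methylheptan-3-yl trifluoromethanesulfonate | C[C@](Cl)([C@H](Br)C[C@@H](OS(=O)(=O)C(F)(F)F)[C@](C)(Cl)CCl)[C@@H]1COC(C)(C)O1 | intermediate (not isolated)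
26 | (4S)-4-[(2R,3R,5S,6S)-3,6-dibromo-2,5,7-trichloro-6-methylheptan-2-yl]-2,2-dimethyl-1,3-dioxolane | C[C@](Cl)([C@H](Br)C[C@H](Cl)[C@@](C)(Br)CCl)[C@@H]1COC(C)(C)O1 | intermediate
27 | (2S,3R,4R,6S,7S)-4,7-dibromo-3,6,8-trichloro-3,7-dimethyloctane-1,2-diol | C[C@](Cl)([C@H](Br)C[C@H](Cl)[C@@](C)(Br)CCl)[C@@H](O)CO | intermediate
28 | (2S,3R,4R,6S,7S)-4,7-dibromo-3,6,8-trichloro-2-hydroxy-3,7-dimethyloctyl 4-methylbenzenesulfonate | C[C@](Cl)([C@H](Br)C[C@H](Cl)[C@@](C)(Br)CCl)[C@@H](O)COS(=O)(=O)c1ccc(C)cc1 | intermediate (not isolated)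
29 | (2S)-2-[(2R,3R,5S,6S)-3,6-dibromo-2,5,7-trichloro-6-methylheptan-2-yl]oxirane | C[C@](Cl)([C@H](Br)C[C@H](Cl)[C@@](C)(Br)CCl)[C@@H]1CO1 | target

## Step count and least certain steps

Total: 21 steps. Longest linear sequence: 18 steps (steps 1–6 and 10–21); the C5–C8 half takes 3 steps (7–9).

**Step 10 (key step).** Poor facial selectivity at C6 is the most likely failure. The only directing element is the quaternary C7, and the transition states that lead to the two C6 epimers differ only in whether methyl or chloromethyl takes the anti or the outside position, so the sense and size of the preference are uncertain and the wanted epimer may be the minor one. Slow cycloaddition to the hindered alkene would also let 13 dimerise. Fallback: the C4–C5 bond is made by a reagent-controlled aldol addition instead. It sets out from aldehyde 6 and uses aldehyde 10. MeMgBr adds to 6 to give (3S)-3-[(4S)-2,2-dimethyl-1,3-dioxolan-4-yl]-3-[(triethylsilyl)oxy]butan-2-ol F1 as a mixture of carbinol epimers, and Dess–Martin oxidation gives (3R)-3-[(4S)-2,2-dimethyl-1,3-dioxolan-4-yl]-3-[(triethylsilyl)oxy]butan-2-one F2. The diisopinocampheylboron enolate of F2 (Ipc2BCl of the hand that attacks the required aldehyde face, Et3N, then 10, oxidative work-up) should give β-hydroxy ketone 15, and the route is rejoined at step 12.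

**Step 19.** Diversion of the triflate into other ionisation pathways is the main risk, because chlorine is a weak neighbouring group. The C3 chlorine could bridge to C6 through a five-membered chloronium ion, bromide could attack the bridging chlorine instead of carbon (giving an alkene that is then halogenated with the wrong orientation), or direct substitution and elimination could compete. Fallback from 24: K2CO3 in methanol closes the chlorohydrin to (4S)-4-{(2R,3R)-3-bromo-2-chloro-4-[(2R,3R)-3-(chloromethyl)-3-methyloxiran-2-yl]butan-2-yl}-2,2-dimethyl-1,3-dioxolane F3 (inversion at C7). LiCl in acetic acid opens the oxirane at C6, the carbon remote from the electron-poor chloromethyl group, to give the tertiary alcohol (2S,3S,5R,6R)-5-bromo-1,3,6-trichloro-6-[(4S)-2,2-dimethyl-1,3-dioxolan-4-yl]-2-methylheptan-2-ol F4. SOBr2 with 2,6-lutidine then replaces the tertiary hydroxyl by bromine with retention through the same chlorine-bridged ion, now formed by ionisation at the tertiary carbon, and the route is rejoined at 26.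

**Step 17.** Loss of regiocontrol in the capture of the bromiranium ion (chloride at C4 instead of C3), direct displacement of the triflate by chloride, or interception of the ion by a dioxolane oxygen could erode the yield; the tertiary carbon carries an oxygenated neighbour that reduces its cationic character. Fallback from epoxide 20: Li2NiBr4 in THF delivers bromide under non-acidic conditions to C4 with inversion, giving (2R,3R,5R,6S)-3-bromo-5-[(tert-butyldimethylsilyl)oxy]-6,7-dichloro-2-[(4S)-2,2-dimethyl-1,3-dioxolan-4-yl]-6-methylheptan-2-ol F5. SOCl2 with pyridine converts the tertiary alcohol into the chloride with retention through the bromiranium ion, and the route is rejoined at 23.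

**Step 3.** Low or reversed 1,2-induction is possible, because an acetonide oxygen is a poor chelating ligand and the ketone may react through a non-chelated arrangement, which would favour the C3 epimer. Fallback from Weinreb amide 2: the two carbon groups are introduced in the opposite order. CH2=CHMgBr converts 2 into 1-[(4S)-2,2-dimethyl-1,3-dioxolan-4-yl]prop-2-en-1-one F6, and methyl is added last (MeLi or MeMgBr with CeCl3, THF, −78 °C). If acyl dioxolanes of this kind react through the Felkin–Anh arrangement, this order gives 4, where the route is rejoined.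

**Step 7.** Insufficient enantioselectivity is the risk, because the two carbon substituents on the new centre of this very small substrate (methyl and the chloromethyl formed in the reaction) are similar in size. Fallback from 8: Et4NCl3 adds chlorine to give racemic 2,3-dichloro-2-methylpropan-1-ol F7. A lipase with vinyl acetate, screened so that the (R)-alcohol reacts faster, converts that enantiomer into (2R)-2,3-dichloro-2-methylpropyl acetate F8 and leaves 9, which is separated and carried into step 8.

## Further compounds

F1 | step 10 | (3S)-3-[(4S)-2,2-dimethyl-1,3-dioxolan-4-yl]-3-[(triethylsilyl)oxy]butan-2-ol (both carbinol epimers) | CC(O)[C@](C)(O[Si](CC)(CC)CC)[C@@H]1COC(C)(C)O1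
F2 | step 10 | (3R)-3-[(4S)-2,2-dimethyl-1,3-dioxolan-4-yl]-3-[(triethylsilyl)oxy]butan-2-one | CC(=O)[C@](C)(O[Si](CC)(CC)CC)[C@@H]1COC(C)(C)O1
F3 | step 19 | (4S)-4-{(2R,3R)-3-bromo-2-chloro-4-[(2R,3R)-3-(chloromethyl)-3-methyloxiran-2-yl]butan-2-yl}-2,2-dimethyl-1,3-dioxolane | C[C@](Cl)([C@H](Br)C[C@H]2O[C@@]2(C)CCl)[C@@H]1COC(C)(C)O1
F4 | step 19 | (2S,3S,5R,6R)-5-bromo-1,3,6-trichloro-6-[(4S)-2,2-dimethyl-1,3-dioxolan-4-yl]-2-methylheptan-2-ol | C[C@](Cl)([C@H](Br)C[C@H](Cl)[C@@](C)(O)CCl)[C@@H]1COC(C)(C)O1
F5 | step 17 | (2R,3R,5R,6S)-3-bromo-5-[(tert-butyldimethylsilyl)oxy]-6,7-dichloro-2-[(4S)-2,2-dimethyl-1,3-dioxolan-4-yl]-6-methylheptan-2-ol | C[C@](O)([C@H](Br)C[C@@H](O[Si](C)(C)C(C)(C)C)[C@](C)(Cl)CCl)[C@@H]1COC(C)(C)O1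
F6 | step 3 | 1-[(4S)-2,2-dimethyl-1,3-dioxolan-4-yl]prop-2-en-1-one | C=CC(=O)[C@@H]1COC(C)(C)O1
F7 | step 7 | racemic 2,3-dichloro-2-methylpropan-1-ol | OCC(C)(Cl)CCl
F8 | step 7 | (2R)-2,3-dichloro-2-methylpropyl acetate | CC(=O)OC[C@@](C)(Cl)CCl
A1 | alternative 1 | (2S,3R)-1,2-dichloro-2-methylhex-5-en-3-ol | C=CC[C@@H](O)[C@](C)(Cl)CCl
A2 | alternative 1 | (4S,5S)-5-bromo-4,6-dichloro-5-methylhex-1-ene | C=CC[C@H](Cl)[C@@](C)(Br)CCl
A3 | alternative 2 | C2 aldehyde with C3–Br, C4–OTES, C6–OTBS, C7–Cl and C8–Cl | O=C[C@](C)(Br)[C@@H](O[Si](CC)(CC)CC)C[C@@H](O[Si](C)(C)C(C)(C)C)[C@](C)(Cl)CCl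
A4 | alternative 2 | terminal epoxide with C3–Br, C4–OTES, C6–OTBS, C7–Cl and C8–Cl | C[C@@](Br)([C@@H](O[Si](CC)(CC)CC)C[C@@H](O[Si](C)(C)C(C)(C)C)[C@](C)(Cl)CCl)[C@@H]1CO1
A5 | alternative 3 | 4-benzyl-3-(bromochloroacetyl)oxazolidin-2-one (auxiliary stereocentre left unspecified in the SMILES of A5 and A7) | O=C(C(Cl)Br)N1C(=O)OCC1Cc1ccccc1
A6 | alternative 3 | (4S)-4-(2-chlorobut-3-en-2-yl)-2,2-dimethyl-1,3-dioxolane with the C3 configuration of the target | C=C[C@](C)(Cl)[C@@H]1COC(C)(C)O1
A7 | alternative 3 | C1–C7 imide with C3–Cl, C4–Br and C6–Cl | C[C@](Cl)([C@H](Br)C[C@H](Cl)C(=O)N1C(=O)OCC1Cc1ccccc1)[C@@H]2COC(C)(C)O2
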